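Where the Ul of this flask stands after 40 h, and in what share, is a question about which clock the flask runs on.

1. where most of what was charged as Ul, at 40 h is found (UlJa / Ym / Ul / UlXi)
2. the largest share itself, whichever of these holds it, in percent of the Ul charged

in all of them: Ja 1.05 equiv

|  | Ul | Xi | remark | time |
|---|---|---|---|---|
| south-east | 0.34 M | 1 equiv (in portions, 3) | run made earlier; portions every 1.0 h |  |
| west | 0.75 M | 1 equiv (in portions, 3) | run made earlier; portions every 1.0 h |  |
| north-east | 0.50 M | 1.5 equiv (in portions, 3) | run made earlier; portions every 1.0 h |  |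
| flask | 0.50 M | 1.00 equiv (in portions, 3) | the portions of Xi follow each other after 1.0 h, the first at the start | 40 h |

| run | time / h | UlJa / % | Ul / % | Ym / % | UlXi / % |
|---|---|---|---|---|---|
| south-east | 3.00 | 5 | 92 | 1 | 6 |
| south-east | 8.00 | 6 | 69 | 6 | 14 |
| south-east | 15.0 | 11 | 55 | 9 | 22 |
| south-east | 25.0 | 13 | 40 | 16 | 26 |
| south-east | 30.0 | 12 | 35 | 18 | 33 |
| west | 6.00 | 12 | 62 | 8 | 16 |
| west | 12.0 | 15 | 41 | 15 | 30 |
| west | 20.0 | 17 | 28 | 22 | 34 |
| west | 25.0 | 17 | 25 | 25 | 36 |
| west | 30.0 | 16 | 22 | 26 | 38 |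
| north-east | 2.50 | 7 | 88 | 0 | 7 |
| north-east | 5.00 | 13 | 67 | 5 | 16 |
| north-east | 10.0 | 11 | 52 | 11 | 27 |
| north-east | 15.0 | 11 | 40 | 15 | 38 |
| north-east | 30.0 | 13 | 20 | 21 | 50 |

(each reading ± 1.5 percentage points)



Two chemists read these runs differently. The first counts the dose, c(Ul) times hours, known as reduced time, here 1200 M·min: Ul meets Ja and Xi in pairs, so at equal equivalents she expects equal dose to give equal shares. Her evidence is the south-east run at 25.0 h and the west run at 12.0 h, with doses of 510 M·min and 540 M·min. One stood twice as long, yet they read Ul 40 % and 41 %, Ym 16 % and 15 %. So she reads the flask off the west run at 26.7 h, between its readings: UlXi 36.7 %, Ym 25.3 %.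

The second counts hours. UlJa turning into Ym involves one species, he says, so it ignores c(Ul). The flask's extra 13.3 h must then add Ym at the west run's late pace, 4 percentage points from 20.0 h to 30.0 h. That gives Ym 30.7 %, still below her UlXi of 36.7 %.

The forecast sides with her, though at 39 % it stands above her 36.7 %: “UlXi holds the largest share.”

The flask gives UlXi at 38.0 %, with Ym at 24.5 %.

    Ul + Ja → UlJa (k = 0.00115 M⁻¹ min⁻¹)
    Xi + Ja → XiJa (k = 7.79 × 10⁻⁴ M⁻¹ min⁻¹)
    Ul + Xi → UlXi (k = 0.00122 M⁻¹ min⁻¹)
    UlJa ⇌ Ym (K = 1.60, k = 0.00401 min⁻¹)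

UlJa and Ym relax towards each other with a half-life of 1.77 h, while Ul has 19 h by the conversion into UlXi, whole charges counted as present at once, ten times as long; the hours view has its region in this flask's opening hours, where at 2.00 h it holds Ym 1.28 % beside UlJa 5.33 %. A neighbouring flask, this recipe at 1.2 M Ul, reaches 2.40 times this flask's dose in the same 40 h, while this flask at 400 h reaches ten times its dose; the neighbour's Ym of 29.6 % lies between this flask's 24.5 % and 31.5 %, its UlXi of 43.7 % between 38.0 % and 48.0 %.

(The numbers in the tables were generated by integration for substances that don't exist, and the scatter is random.)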